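**Plan**

- Numbering used: C2(OH)–C1=C10(Me)–C9–C8(O‑methacryloyl)–C7–C6(O‑lactone)–C5=C4(Me)–C3(OAc); C11(=CH2)–C12(=O) is the acrylate unit of the lactone.
- Retrosynthesis: remove PMB and the two acyl groups; cut the lactone at O–C6 and C7–C11 together, back to 2‑bromoacrylic acid and the all‑E diene 12; cut 12 at C10–Me/C1–C2 (alkyne carbometalation), C8–C9 (propargylation) and C5–C6 (Heck).
- Enabling feature: ring carbon C6 is allylic to C4=C5, so O–C6–C5=C4 is a π‑allyl‑Pd carboxylate in disguise and C6–C7 is the remnant of a diene C=C; the product stays ionisable at C6, so that centre can self‑correct.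
- Forward: the C3–C8 chain first, then C9–C10–C1 and C2; the only ring (the α‑methylene‑γ‑butyrolactone) closes in step 8; esters and deprotection last.
- Stereochemistry: C8 by catalyst‑controlled propargylation; C7 by 1,2‑induction from C8 in the carbopalladation; C6 by Pd‑mediated equilibration to the 6,7‑trans lactone; both trisubstituted E alkenes by syn‑carboalumination.

Key step: step 8

Assumption: (R)‑TRIP is taken to deliver the (R)‑carbinol at C8, by analogy with aryl and alkenyl aldehydes; if the sense proves opposite, the enantiomeric catalyst is used.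

**Route**

Step 1
Reactants: 1 propargyl alcohol
Product: 3 (E)-3-iodo-2-methylprop-2-en-1-ol, via alkenylalane 2 (not isolated)
Conditions: Me3Al, Cp2ZrCl2, CH2Cl2, 0 °C→rt; then I2, THF, −30→0 °C; aq. K2CO3 work-up
Reagents that add atoms: trimethylaluminium C[Al](C)C; iodine II
Why: Zr‑catalysed syn‑carboalumination of the terminal alkyne (Negishi) places Me on the internal carbon and Al cis to it on the terminal carbon, and iodinolysis with retention should give the E vinyl iodide that fixes the C4=C5 geometry.

Step 2
Reactants: 3 (E)-3-iodo-2-methylprop-2-en-1-ol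
Product: 4 (E)-1-(tert-butyldimethylsilyloxy)-3-iodo-2-methylprop-2-ene
Conditions: TBSCl, imidazole, DMF, rt
Reagents that add atoms: tert-butyldimethylsilyl chloride CC(C)(C)[Si](C)(C)Cl
Why: Standard silylation of a primary alcohol; the silyl ether is a non‑ionisable C3–O group for the later Pd(0) step.

Step 3
Reactants: 4 vinyl iodide TBS ether; 5 acrolein
Product: 6 (2E,4E)-6-(tert-butyldimethylsilyloxy)-5-methylhexa-2,4-dienal
Conditions: Pd(OAc)2 (5 mol%), NaHCO3, n-Bu4NCl, DMF, 40 °C
Reagents that add atoms: none
Why: Heck reaction under Jeffery conditions; the vinyl iodide couples with retention at C4=C5 and syn β‑hydride elimination should give the E C6=C7 bond.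

Step 4
Reactants: 6 dienal; 7 allenylboronic acid pinacol ester
Product: 8 (4R,5E,7E)-9-(tert-butyldimethylsilyloxy)-8-methylnona-5,7-dien-1-yn-4-ol
Conditions: (R)-TRIP (5 mol%), 4 Å MS, toluene, 0 °C; aq. work-up
Reagents that add atoms: none
Why: Chiral phosphoric acid‑catalysed asymmetric propargylation: the allenylboronate transfers a propargyl group through a closed six‑membered SE2′ transition state, adding 1,2 to the dienal and setting C8 (R) by catalyst control.

Step 5
Reactants: 8 homopropargylic dienol
Product: 9 (4R,5E,7E)-4,9-bis(tert-butyldimethylsilyloxy)-8-methylnona-5,7-dien-1-yne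
Conditions: TBSCl, imidazole, DMAP (cat.), DMF, rt
Reagents that add atoms: tert-butyldimethylsilyl chloride CC(C)(C)[Si](C)(C)Cl
Why: Silylation of the secondary alcohol; the bulky, non‑coordinating and non‑ionisable C8–OTBS group is the stereodirecting element for step 8.

Step 6
Reactants: 9 bis‑TBS dienyne
Product: 11 (2E,5R,6E,8E)-5,10-bis(tert-butyldimethylsilyloxy)-3,9-dimethyldeca-2,6,8-trien-1-ol, via alkenylalane 10 (not isolated)
Conditions: Me3Al, Cp2ZrCl2 (30 mol%), CH2Cl2, 0 °C→rt; then n-BuLi, THF, −78 °C; (CH2O)n, −78 °C→rt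
Reagents that add atoms: trimethylaluminium C[Al](C)C; formaldehyde (as paraformaldehyde) C=O
Why: Negishi carboalumination is regio‑ and syn‑selective for the terminal alkyne (the internal conjugated diene is inert), and hydroxymethylation of the derived alanate with retention should give the E C10=C1 allylic alcohol.

Step 7
Reactants: 11 trienol
Product: 12 (2E,5R,6E,8E)-5,10-bis(tert-butyldimethylsilyloxy)-1-(4-methoxybenzyloxy)-3,9-dimethyldeca-2,6,8-triene
Conditions: NaH, PMBCl, n-Bu4NI (cat.), THF/DMF, 0 °C→rt
Reagents that add atoms: 4-methoxybenzyl chloride COc1ccc(CCl)cc1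
Why: Williamson etherification of the primary allylic alkoxide; PMB is orthogonal to the silyl ethers and to the esters of the endgame.

Step 8
Reactants: 12 diene; 13 2-bromoacrylic acid
Product: 15 6,7-trans α-methylene-γ-butyrolactone with C8–OTBS and C3–OTBS and C2–OPMB (C6/C7/C8 configured as in the target), via 6-epi-lactone 14 (not isolated)
Conditions: 13 (2 equiv, slow addition), Pd(OAc)2 (10 mol%), PPh3 (30 mol%), NaHCO3, n-Bu4NCl, DMF, 70 °C
Reagents that add atoms: none
Why: Proposed new method: oxidative addition of Pd(0) into the C–Br bond of 13 gives a 1‑carboxyvinyl‑Pd(II) species that inserts the C6=C7 end of the diene, placing the vinyl carbon on C7 (the terminus that does not become quaternary) and Pd on the C6–C5–C4 allyl, which the pendant carboxylate then captures at C6; the closest known reaction type is the Larock heteroannulation of 1,3‑dienes by aryl or vinylic halides carrying an OH, NHR or CO2H group, which is not established for 2‑bromoacrylic acid on an acyclic internal diene bearing an allylic stereocentre. The lactone closes 5‑exo on the π‑allyl (O to C6), whereas closure at C4 would need a seven‑membered ring and a quaternary centre. C7 is set in the insertion by the C8 stereocentre: in the A(1,3)‑minimised conformer (C8–H in the diene plane) the vinyl‑Pd should add anti to the bulky OTBS group, which places the new C7–C11 bond anti to C8–O in the zigzag, as the target requires. C6 need not be set kinetically, because the product is an allylic carboxylate that Pd(0)/PPh3 re‑ionises, so the C6 epimer 14 (expected from syn insertion on the E alkene followed by external attack) should drain through the same π‑allyl carboxylate into the more stable 6,7‑trans lactone 15, which makes the step convergent for C6 and for the C6=C7 geometry of the diene. The E geometry of C4=C5 should survive because syn/anti exchange at C4 would require an η1‑allyl at the tertiary carbon. The step needs chemoselectivity for the conjugated diene over the isolated trisubstituted C10=C1 alkene (inert to carbopalladation) and no ionisation at C3 or C8, which is secured by carrying both oxygens as silyl ethers and not as esters.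

Step 9
Reactants: 15 bis‑TBS lactone
Product: 16 lactone diol (C8–OH and C3–OH free; C2–OPMB)
Conditions: HF·pyridine, pyridine, THF, 0 °C→rt
Reagents that add atoms: none
Why: Fluoride‑mediated desilylation of both TBS ethers; buffered HF·pyridine should leave the PMB ether, the allylic lactone C–O bond and the exocyclic methylene untouched.

Step 10
Reactants: 16 lactone diol
Product: 17 C3 monoacetate (C8–OH free; C2–OPMB)
Conditions: AcCl (1.1 equiv), 2,4,6-collidine, CH2Cl2, −78 °C
Reagents that add atoms: acetyl chloride CC(Cl)=O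
Why: Selective acylation: the unhindered primary allylic alcohol should react far faster than the secondary C8 alcohol flanked by the ring.

Step 11
Reactants: 17 monoacetate
Product: 18 C8 methacrylate C3 acetate (C2–OPMB)
Conditions: methacrylic anhydride, Et3N, DMAP (cat.), CH2Cl2, 0 °C→rt
Reagents that add atoms: methacrylic anhydride C=C(C)C(=O)OC(=O)C(C)=C
Why: DMAP‑catalysed acyl transfer to the secondary alcohol with retention at C8; any 8,12‑translactonisation would give the less stable cis‑disubstituted lactone and is not expected to compete.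

Step 12
Reactants: 18 PMB ether
Product: 19 target CNP0323189.1
Conditions: DDQ, CH2Cl2/pH 7 buffer, 0 °C
Reagents that add atoms: none
Why: Oxidative PMB ether cleavage (benzylic hydride abstraction by DDQ, then hydrolysis of the oxocarbenium ion) releases the C2 alcohol under neutral conditions that spare both esters and the α‑methylene lactone.

**Compound list**

1 | propargyl alcohol | C#CCO | starting material
2 | dimethyl[(E)-3-(dimethylalumanyloxy)-2-methylprop-1-enyl]alumane (alkenylalane) | C[Al](C)/C=C(\C)CO[Al](C)C | intermediate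
3 | (E)-3-iodo-2-methylprop-2-en-1-ol | OC/C(C)=C/I | intermediate
4 | (E)-1-(tert-butyldimethylsilyloxy)-3-iodo-2-methylprop-2-ene | CC(C)(C)[Si](C)(C)OC/C(C)=C/I | intermediate
5 | acrolein | C=CC=O | starting material
6 | (2E,4E)-6-(tert-butyldimethylsilyloxy)-5-methylhexa-2,4-dienal | CC(C)(C)[Si](C)(C)OC/C(C)=C/C=C/C=O | intermediate
7 | allenylboronic acid pinacol ester | C=C=CB1OC(C)(C)C(C)(C)O1 | starting material
8 | (4R,5E,7E)-9-(tert-butyldimethylsilyloxy)-8-methylnona-5,7-dien-1-yn-4-ol | C#CC[C@@H](O)/C=C/C=C(\C)CO[Si](C)(C)C(C)(C)C | intermediate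
9 | (4R,5E,7E)-4,9-bis(tert-butyldimethylsilyloxy)-8-methylnona-5,7-dien-1-yne | C#CC[C@@H](O[Si](C)(C)C(C)(C)C)/C=C/C=C(\C)CO[Si](C)(C)C(C)(C)C | intermediate
10 | (E)-alkenyldimethylalane from carboalumination of 9 (Al on C1, cis to the C10 methyl) | C[Al](C)/C=C(\C)C[C@@H](O[Si](C)(C)C(C)(C)C)/C=C/C=C(\C)CO[Si](C)(C)C(C)(C)C | intermediate
11 | (2E,5R,6E,8E)-5,10-bis(tert-butyldimethylsilyloxy)-3,9-dimethyldeca-2,6,8-trien-1-ol | OC/C=C(\C)C[C@@H](O[Si](C)(C)C(C)(C)C)/C=C/C=C(\C)CO[Si](C)(C)C(C)(C)C | intermediate
12 | (2E,5R,6E,8E)-5,10-bis(tert-butyldimethylsilyloxy)-1-(4-methoxybenzyloxy)-3,9-dimethyldeca-2,6,8-triene | COc1ccc(COC/C=C(\C)C[C@@H](O[Si](C)(C)C(C)(C)C)/C=C/C=C(\C)CO[Si](C)(C)C(C)(C)C)cc1 | intermediate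
13 | 2-bromoacrylic acid | C=C(Br)C(=O)O | starting material
14 | 6-epi-lactone: 6,7-cis α-methylene-γ-butyrolactone, C7 and C8 as in 15 | COc1ccc(COC/C=C(\C)C[C@@H](O[Si](C)(C)C(C)(C)C)[C@H]2C(=C)C(=O)O[C@H]2/C=C(\C)CO[Si](C)(C)C(C)(C)C)cc1 | intermediate
15 | 6,7-trans α-methylene-γ-butyrolactone; C7 bears the (1R,3E)-1-(TBS-oxy)-3-methyl-5-(PMB-oxy)pent-3-enyl chain and C6 the (E)-3-(TBS-oxy)-2-methylprop-1-enyl group; C6/C7/C8 as in the target | COc1ccc(COC/C=C(\C)C[C@@H](O[Si](C)(C)C(C)(C)C)[C@H]2C(=C)C(=O)O[C@@H]2/C=C(\C)CO[Si](C)(C)C(C)(C)C)cc1 | intermediate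
16 | lactone diol: as 15 with C8–OH and C3–OH free | COc1ccc(COC/C=C(\C)C[C@@H](O)[C@H]2C(=C)C(=O)O[C@@H]2/C=C(\C)CO)cc1 | intermediate
17 | C3 acetate: as 16 with C3–OAc and C8–OH free | COc1ccc(COC/C=C(\C)C[C@@H](O)[C@H]2C(=C)C(=O)O[C@@H]2/C=C(\C)COC(C)=O)cc1 | intermediate
18 | C8 methacrylate C3 acetate with C2–OPMB | COc1ccc(COC/C=C(\C)C[C@@H](OC(=O)C(C)=C)[C@H]2C(=C)C(=O)O[C@@H]2/C=C(\C)COC(C)=O)cc1 | intermediate
19 | CNP0323189.1, (6R,7R,8R) in the numbering above | C=C(C)C(=O)O[C@H](C/C(C)=C/CO)[C@H]1C(=C)C(=O)O[C@@H]1/C=C(\C)COC(C)=O | target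

**Summary**

Total steps: 12. Longest linear sequence: 12 steps (from propargyl alcohol 1).

**Steps most likely to fail**

1. Step 8 (proposed new method). Migratory insertion may be slow at the internal, α‑branched diene terminus, so that Heck‑type β‑hydride elimination to trienes, oligomerisation of the bromo acid or low facial discrimination at C7 takes over; prolonged exposure to Pd(0) could also erode the C4=C5 geometry or isomerise the exocyclic methylene. The fallback uses known radical chemistry, sets out from 12 and comes back at 15. Mn(OAc)3‑mediated oxidative lactone annulation of 12 with ethyl hydrogen malonate (Cu(OAc)2 cat., KOAc, AcOH, 40 °C) adds the malonyl radical to C7; the allyl radical is oxidised to the cation and the carboxyl group closes on C6 to give the α‑ethoxycarbonyl lactone F1, at which stage C7 epimers would be separated. Saponification (LiOH, THF/H2O) and acidification relactonise to the α‑carboxy lactone F2. Decarboxylative Mannich methylenation (aq. HCHO, Et2NH, NaOAc/AcOH) then installs the exocyclic methylene and returns 15.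

2. Step 6. The Lewis‑acidic Al/Zr system may ionise or methylate the doubly allylic C8 silyl ether or carbometalate the diene, and hydroxymethylation of the alane may stay incomplete. The fallback sets out from 9 and comes back at 11. Deprotonation of the alkyne (n‑BuLi, THF, −78 °C) and addition of paraformaldehyde give the propargylic alcohol F3. Hydroxyl‑directed trans‑hydroalumination with Red‑Al followed by iodinolysis gives the (Z)-3-iodo allylic alcohol F4, with iodine on C10 cis to CH2OH. Me2CuLi replaces iodine by methyl with retention and delivers 11 with the same E geometry.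

3. Step 4. Enantioface discrimination may be insufficient on the extended dienal, or the allenyl group may be transferred instead of the propargyl group. The fallback sets out from 6 and comes back at 8. Barbier propargylation (propargyl bromide, Zn, THF/aq. NH4Cl) gives the racemic homopropargylic alcohol F5. Lipase‑catalysed kinetic resolution (Amano PS, vinyl acetate) is expected to acylate the (R)‑alcohol (large dienyl, medium propargyl; Kazlauskas rule) to the (R)‑acetate F6, which is separated from the unreacted (S)‑alcohol. Methanolysis (K2CO3, MeOH) returns 8.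

**Further compounds**

F1 | step 8 | α-ethoxycarbonyl lactone (as 15 with H and CO2Et on C11 in place of the methylene) | COc1ccc(COC/C=C(\C)C[C@@H](O[Si](C)(C)C(C)(C)C)[C@H]2C(C(=O)OCC)C(=O)O[C@@H]2/C=C(\C)CO[Si](C)(C)C(C)(C)C)cc1
F2 | step 8 | α-carboxy lactone (as 15 with H and CO2H on C11 in place of the methylene) | COc1ccc(COC/C=C(\C)C[C@@H](O[Si](C)(C)C(C)(C)C)[C@H]2C(C(=O)O)C(=O)O[C@@H]2/C=C(\C)CO[Si](C)(C)C(C)(C)C)cc1
F3 | step 6 | (5R,6E,8E)-5,10-bis(tert-butyldimethylsilyloxy)-9-methyldeca-6,8-dien-2-yn-1-ol | OCC#CC[C@@H](O[Si](C)(C)C(C)(C)C)/C=C/C=C(\C)CO[Si](C)(C)C(C)(C)C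
F4 | step 6 | (2Z,5R,6E,8E)-5,10-bis(tert-butyldimethylsilyloxy)-3-iodo-9-methyldeca-2,6,8-trien-1-ol | OC/C=C(\I)C[C@@H](O[Si](C)(C)C(C)(C)C)/C=C/C=C(\C)CO[Si](C)(C)C(C)(C)C
F5 | step 4 | racemic (5E,7E)-9-(tert-butyldimethylsilyloxy)-8-methylnona-5,7-dien-1-yn-4-ol | C#CCC(O)/C=C/C=C(\C)CO[Si](C)(C)C(C)(C)C
F6 | step 4 | (4R,5E,7E)-9-(tert-butyldimethylsilyloxy)-8-methylnona-5,7-dien-1-yn-4-yl acetate | C#CC[C@@H](OC(C)=O)/C=C/C=C(\C)CO[Si](C)(C)C(C)(C)C
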